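The ring is disconnected at C1–C2 and C3–C4 (ring numbering: C1 carbinol carbon, C3 CHCl, C4 CBrCH3). This leaves the C2–C3 ethano unit and a C4–C5–C6–C1 chain whose ends are the two fully substituted, heteroatom-bearing ring carbons. These ends are the diene termini of 3-hydroxy-6-methyl-2-pyrone, which already holds the C1 oxygen, the first side-chain carbon (its lactone carbonyl) and the C4 methyl. One cinchona-base-catalysed Diels–Alder reaction with an acrylate forms both bonds and sets C1. The lactone bridge is later expelled from C4 to place a C3=C4 alkene, which the C1 hydroxyl converts into the trans Cl/Br pair.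

Key step: step 1

Remark: pyranone 1 is treated as a catalogue compound, and one calibration run each settles the choice between the pseudo-enantiomers of the cinchona base (step 1) and between the enantiomers of the Ipc reagent (step 8).

Step 1
Reactants: 1 3-hydroxy-6-methyl-2H-pyran-2-one; 2 benzyl acrylate
Product: 3 benzyl (1S,4R,5S)-4-hydroxy-1-methyl-3-oxo-2-oxabicyclo[2.2.2]oct-7-ene-5-carboxylate
Conditions: quinine- or quinidine-derived 6'-hydroxy cinchona base (cupreine or cupreidine 9-O-benzyl ether, 10 mol %; whichever gives the drawn configuration of 3), EtOAc, rt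
Reagents that add atoms: none
Why: The catalyst amine deprotonates the 3-hydroxyl, and the oxido-diene, ion-paired with the chiral ammonium while the 6'-OH hydrogen-bonds the acrylate, adds through pyrone C6 to the acrylate β-carbon and closes from the α-carbon onto pyrone C3 (asynchronous [4+2]; at the stepwise limit a vinylogous Michael addition followed by a 6-(enolexo)-exo-trig aldol closure). The closest known reaction type is the cinchona-base-catalysed Diels–Alder reaction of 3-hydroxy-2-pyrones with acrylates and other electron-poor alkenes. The carbocycle is closed by cycloaddition across the diene termini, giving a 2-oxabicyclo[2.2.2]octene whose lactone bridges future C1 and C4. The C1 carbinol stereocentre is set by the catalyst, which shields one face of the ion-paired diene; the C4 bridgehead is fixed by the bridge, and the ester-bearing carbon (endo expected) is erased in step 3. The step needs regioselectivity (ester carbon to the hydroxylated terminus, CH2 to the methyl-bearing terminus), which the oxido group secures by making pyrone C6 the nucleophilic terminus; the ester then marks the ring arm that will carry the halogens.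

Step 2
Reactants: 3 benzyl (1S,4R,5S)-4-hydroxy-1-methyl-3-oxo-2-oxabicyclo[2.2.2]oct-7-ene-5-carboxylate
Product: 4 (1R,4R,5S)-4-hydroxy-1-methyl-3-oxo-2-oxabicyclo[2.2.2]octane-5-carboxylic acid
Conditions: H2 (1 atm), Pd/C (5 %), EtOAc, rt
Reagents that add atoms: none
Why: Catalytic hydrogenation should saturate the strained bridge alkene (future C5–C6) and hydrogenolyse the benzyl ester in the same operation, without touching a stereocentre.

Step 3
Reactants: 4 (1R,4R,5S)-4-hydroxy-1-methyl-3-oxo-2-oxabicyclo[2.2.2]octane-5-carboxylic acid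
Product: 5 (1R,4R)-4-hydroxy-1-methyl-2-oxabicyclo[2.2.2]oct-5-en-3-one
Conditions: 9-(2-chlorophenyl)acridine (10 mol %), Co(dmgH)2(py)Cl (5 mol %), CH2Cl2/MeCN, 400 nm LEDs, rt, N2
Reagents that add atoms: none
Why: Photoinduced decarboxylation gives the secondary radical at future C2, and the cobaloxime removes its only β-hydrogen (on future C3), so the alkene is placed on the acrylate-derived arm (dehydrodecarboxylation of an aliphatic acid).

Step 4
Reactants: 5 (1R,4R)-4-hydroxy-1-methyl-2-oxabicyclo[2.2.2]oct-5-en-3-one
Product: 6 (1R)-1-hydroxy-4-methylcyclohex-3-ene-1-carboxylic acid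
Conditions: Pd(PPh3)4 (5 mol %, zerovalent palladium), NaBH4 (2 equiv), THF, 0 °C to rt; then 1 M HCl
Reagents that add atoms: none
Why: Zerovalent palladium ionises the tertiary allylic lactone C–O bond to a π-allyl carboxylate, and hydride should attack the less substituted terminus (C2), leaving the trisubstituted C3=C4 alkene (Tsuji–Trost-type hydride reduction of an allylic ester); C1 is untouched.

Step 5
Reactants: 6 (1R)-1-hydroxy-4-methylcyclohex-3-ene-1-carboxylic acid
Product: 7 1-[(1R)-1-hydroxy-4-methylcyclohex-3-en-1-yl]ethan-1-one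
Conditions: MeLi (3.3 equiv), THF/Et2O, 0 °C to rt; inverse quench into aq. NH4Cl
Reagents that add atoms: methyllithium, [Li]C
Why: Methyllithium adds once to the lithium carboxylate to give a gem-diolate that collapses to the methyl ketone only on work-up (ketone synthesis from a carboxylic acid and an organolithium).

Step 6
Reactants: 7 1-[(1R)-1-hydroxy-4-methylcyclohex-3-en-1-yl]ethan-1-one
Product: 8 1-[(1S,2S,4R)-2-chloro-1-methyl-7-oxabicyclo[2.2.1]heptan-4-yl]ethan-1-one
Conditions: N-chlorosuccinimide (1.1 equiv), Ph3P=S (5 mol %), CH2Cl2, 0 °C to rt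
Reagents that add atoms: N-chlorosuccinimide, O=C1CCC(=O)N1Cl
Why: Only the chloronium ion on the alkene face opposite the tertiary hydroxyl can be opened by that hydroxyl at the tertiary carbon C4 (transannular chloroetherification), so C1 dictates the C3 chlorine configuration, anti to the oxygen bridge.

Step 7
Reactants: 8 1-[(1S,2S,4R)-2-chloro-1-methyl-7-oxabicyclo[2.2.1]heptan-4-yl]ethan-1-one
Product: 10 1-[(1R,3S,4S)-4-bromo-3-chloro-1-hydroxy-4-methylcyclohexyl]ethan-1-one, via O-dibromoboryl ether 9 (not isolated)
Conditions: BBr3 (1.1 equiv), CH2Cl2, −78 to −40 °C; then cold aq. NaHCO3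
Reagents that add atoms: boron tribromide, BrB(Br)Br
Why: The Lewis acid should cleave C4–O rather than C1–O (an α-acyl cation is disfavoured), and the anti-periplanar C3 chlorine assists ionisation so that bromide enters C4 from the face the oxygen left, giving the trans bromochloride with Br cis to the C1 hydroxyl (ether cleavage with neighbouring-group participation).

Step 8
Reactants: 10 1-[(1R,3S,4S)-4-bromo-3-chloro-1-hydroxy-4-methylcyclohexyl]ethan-1-one; 11 3-methylbut-2-enal
Product: 12 (3S)-1-[(1R,3S,4S)-4-bromo-3-chloro-1-hydroxy-4-methylcyclohexyl]-3-hydroxy-5-methylhex-4-en-1-one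
Conditions: Ipc2BCl (2.2 equiv; enantiomer chosen for the configuration of the new carbinol in 12), Et3N (2.5 equiv), Et2O, −78 to 0 °C; then 11, −78 to −20 °C; H2O2, pH 7 buffer, MeOH, 0 °C
Reagents that add atoms: none
Why: The diisopinocampheylboron enolate of the methyl ketone adds to the aldehyde through a cyclic transition state (boron aldol reaction), and the reagent is expected to select the Si face of the aldehyde to give the (S)-carbinol under amine conditions mild enough for the tertiary bromide.

Step 9
Reactants: 12 (3S)-1-[(1R,3S,4S)-4-bromo-3-chloro-1-hydroxy-4-methylcyclohexyl]-3-hydroxy-5-methylhex-4-en-1-one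
Product: 13 (1R,3S,4S)-4-bromo-3-chloro-1-[(4S)-4-hydroxy-6-methylhepta-1,5-dien-2-yl]-4-methylcyclohexan-1-ol
Conditions: Cp2TiMe2 (4 equiv, tetravalent titanium), toluene/THF, 65 °C, dark; then aq. NaHCO3
Reagents that add atoms: dimethyltitanocene, C[Ti](C)(C1C=CC=C1)C1C=CC=C1
Why: Petasis methylenation converts the hindered β-hydroxy ketone into the 1,1-disubstituted alkene without a basic ylide, so retro-aldol cleavage and elimination of the tertiary bromide should be avoided.

Compound list
1 | 3-hydroxy-6-methyl-2H-pyran-2-one | CC1=CC=C(O)C(=O)O1 | starting material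
2 | benzyl acrylate | C=CC(=O)OCc1ccccc1 | starting material
3 | benzyl (1S,4R,5S)-4-hydroxy-1-methyl-3-oxo-2-oxabicyclo[2.2.2]oct-7-ene-5-carboxylate (ester syn to the etheno bridge) | O=C1O[C@]2(C)C=C[C@@]1(O)[C@@H](C(=O)OCc1ccccc1)C2 | intermediate
4 | (1R,4R,5S)-4-hydroxy-1-methyl-3-oxo-2-oxabicyclo[2.2.2]octane-5-carboxylic acid | O=C1O[C@]2(C)CC[C@@]1(O)[C@@H](C(=O)O)C2 | intermediate
5 | (1R,4R)-4-hydroxy-1-methyl-2-oxabicyclo[2.2.2]oct-5-en-3-one | O=C1O[C@]2(C)CC[C@@]1(O)C=C2 | intermediate
6 | (1R)-1-hydroxy-4-methylcyclohex-3-ene-1-carboxylic acid | OC(=O)[C@@]1(O)CCC(C)=CC1 | intermediate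
7 | 1-[(1R)-1-hydroxy-4-methylcyclohex-3-en-1-yl]ethan-1-one | CC(=O)[C@@]1(O)CCC(C)=CC1 | intermediate
8 | 1-[(1S,2S,4R)-2-chloro-1-methyl-7-oxabicyclo[2.2.1]heptan-4-yl]ethan-1-one (chlorine anti to the oxygen bridge) | CC(=O)[C@]12CC[C@](C)(O1)[C@@H](Cl)C2 | intermediate
9 | O-dibromoboryl ether of 10 | CC(=O)[C@@]1(OB(Br)Br)CC[C@](C)(Br)[C@@H](Cl)C1 | intermediate
10 | 1-[(1R,3S,4S)-4-bromo-3-chloro-1-hydroxy-4-methylcyclohexyl]ethan-1-one | CC(=O)[C@@]1(O)CC[C@](C)(Br)[C@@H](Cl)C1 | intermediate
11 | 3-methylbut-2-enal | CC(C)=CC=O | starting material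
12 | (3S)-1-[(1R,3S,4S)-4-bromo-3-chloro-1-hydroxy-4-methylcyclohexyl]-3-hydroxy-5-methylhex-4-en-1-one | CC(C)=C[C@@H](O)CC(=O)[C@@]1(O)CC[C@](C)(Br)[C@@H](Cl)C1 | intermediate
13 | (1R,3S,4S)-4-bromo-3-chloro-1-[(4S)-4-hydroxy-6-methylhepta-1,5-dien-2-yl]-4-methylcyclohexan-1-ol | C=C(C[C@H](O)C=C(C)C)[C@@]1(O)CC[C@](C)(Br)[C@@H](Cl)C1 | target

Total step count: 9. Longest linear sequence: 9 steps (1 to 13).

Steps most likely to fail

Step 7. Ionising the chlorine-deactivated bridging ether needs a strong Lewis acid, under which the new tertiary bromide may lose HBr, the cation may be captured from the wrong face, or the hydroxy bromide may re-close to the ether on work-up. The fallback sets out from 7 and reaches the same chlorine-bridged cation from a carbinol, which ionises under much milder conditions. Hydroxyl-directed epoxidation (VO(acac)2, t-BuOOH, CH2Cl2) should give 1-[(1R,3R,6S)-3-hydroxy-6-methyl-7-oxabicyclo[4.1.0]heptan-3-yl]ethan-1-one F1, with the epoxide syn to the hydroxyl. Chloride opening at the secondary epoxide carbon with inversion (LiCl, AcOH, THF) should give 1-[(1R,3S,4S)-3-chloro-1,4-dihydroxy-4-methylcyclohexyl]ethan-1-one F2. Exchange of its C4 hydroxyl for bromide (48 % HBr, pentane, 0 °C) comes back to the route at 10.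

Step 4. Hydride may be delivered to the methyl-bearing allyl terminus, leaving the alkene on C2=C3 and creating a C4–H centre, or borohydride may reduce the lactone carbonyl before ionisation. The fallback sets out from 5 and replaces the π-allyl pathway by an anti-SN2′ reduction with a copper hydride, [(Ph3P)CuH]6 (monovalent copper) in toluene/THF at rt. Hydride then enters C2 and the double bond shifts to C3=C4 by mechanism; the sequence comes back at 6 and makes no new compound.

Step 8. Facial selectivity at the aldehyde may be poor, and the free tertiary hydroxyl may interfere with the boron reagent. The fallback sets out from 10: silylation of both the hydroxyl and the ketone (TMSOTf, Et3N, CH2Cl2, 0 °C) should give [(1R,3S,4S)-4-bromo-3-chloro-4-methyl-1-{1-[(trimethylsilyl)oxy]ethenyl}cyclohexyl]oxy(trimethyl)silane F3. A Mukaiyama aldol addition to 11 under a tartrate-derived chiral acyloxyborane (20 mol %, EtCN, −78 °C), with acidic work-up (1 M HCl/THF) to remove both silyl groups, comes back at 12.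

Further compounds
F1 | step 7 | 1-[(1R,3R,6S)-3-hydroxy-6-methyl-7-oxabicyclo[4.1.0]heptan-3-yl]ethan-1-one | CC(=O)[C@@]1(O)CC[C@]2(C)O[C@@H]2C1
F2 | step 7 | 1-[(1R,3S,4S)-3-chloro-1,4-dihydroxy-4-methylcyclohexyl]ethan-1-one | CC(=O)[C@@]1(O)CC[C@](C)(O)[C@@H](Cl)C1
F0 | step 4 | none | none
F3 | step 8 | [(1R,3S,4S)-4-bromo-3-chloro-4-methyl-1-{1-[(trimethylsilyl)oxy]ethenyl}cyclohexyl]oxy(trimethyl)silane | C=C(O[Si](C)(C)C)[C@@]1(O[Si](C)(C)C)CC[C@](C)(Br)[C@@H](Cl)C1
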